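A one-step world ends when one reagent is spent. Tuesday's run, with 1.50 equivalents of coupling partner, does not look like that: at 15.0 min you still read 60.4% starting material.

| flask | starting material | coupling partner | remark | time |
|---|---|---|---|---|
| Tuesday's | 0.050 M | 0.075 M | run made earlier |  |
| Thursday's | 0.050 M | 0.050 M | run made earlier |  |
| Sunday's | 0.050 M | 0.11 M | run made earlier |  |
| zeta | 0.050 M | 0.0750 M | everything together at the start | 15 min |
| theta | 0.050 M (fed, over 6.0 min) | 0.0750 M | all else is in the flask from the start; the feed brings no volume worth counting | 15 min |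
| alpha | 0.050 M | 0.0750 M (fed, over 6.0 min) | all else is in the flask from the start; the feed brings no volume worth counting | 15 min |

| run | time / min | isomer of the product / % | target / % | starting material / % |
|---|---|---|---|---|
| Tuesday's | 3.00 | 30.0 | 1.4 | 66.9 |
| Tuesday's | 6.00 | 33.4 | 1.7 | 62.1 |
| Tuesday's | 10.0 | 36.5 | 1.1 | 60.5 |
| Tuesday's | 12.0 | 35.6 | 2.1 | 60.2 |
| Tuesday's | 15.0 | 36.3 | 2.0 | 60.4 |
| Thursday's | 1.33 | 19.2 | 1.1 | 78.0 |
| Thursday's | 2.50 | 24.1 | 1.5 | 72.8 |
| Thursday's | 5.00 | 28.5 | 1.2 | 68.4 |
| Thursday's | 10.0 | 30.0 | 1.1 | 65.6 |
| Thursday's | 20.0 | 32.4 | 1.7 | 64.5 |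
| Sunday's | 1.50 | 28.5 | 1.2 | 68.3 |
| Sunday's | 5.00 | 38.0 | 2.3 | 58.9 |
| Sunday's | 8.00 | 39.8 | 1.2 | 57.2 |
| Sunday's | 12.0 | 40.7 | 3.9 | 55.5 |
| Sunday's | 20.0 | 42.0 | 2.0 | 54.0 |

(scatter of a reading: 0.5 percentage points)

1. the flask that comes out highest in amount of isomer of the product, in percent of the starting material charged, or "all alike" when all lie within 1.5 percentage points (zeta / theta / alpha / all alike)
2. isomer of the product at the end, in percent of the starting material charged, zeta
3. isomer of the product at the end, in percent of the starting material charged, theta
4. isomer of the product at the end, in percent of the starting material charged, alpha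



Suppose the stall means that the partner has gone, partly by a second loss. Let e be the equivalents charged and y the fraction of the starting material coupled, isomer of the product plus target. Then (e − y)/y is the partner lost per partner coupled. Dividing by e allows for a loss that grows with partner:

w = (e − y)/(y e), so y = e/(1 + w e)

Tuesday's readings give w = 1.94, Thursday's 1.93, Sunday's 1.82. This w, the loss ratio per equivalent, is a lumped number read from the readings, not a rate constant, and w = 0 stands for no loss of partner.

Now the ladder of times. Tuesday's isomer reads 30.0% by 3.00 min, against 36.3% at the end, so coupling is mostly over in a time shorter than the feed, and the feed is shorter than the run. I therefore reckon a feed as 2.00 successive batches. Zeta repeats Tuesday's run. In alpha, the second portion of partner meets what the first left. In theta, I count the first portion of starting material only, assuming the partner has gone before the second arrives.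

alpha, first portion: y = 30.5%

alpha, second portion: y = 24.2%

alpha, isomer: 51.9%

theta, isomer: 20.8%

The forecast differs (“something stops working rather than running out”): it puts zeta highest, with 36.2%, 13% and 21% for zeta, theta and alpha.

The flask gives alpha highest, with 36.8%, 14.6% and 52.9% for zeta, theta and alpha.

    starting material + coupling partner → isomer of the product (k = 0.120 L mol⁻¹ s⁻¹)
    starting material ⇌ tautomer (K = 0.0260, k = 0.00900 s⁻¹)
    2 coupling partner → homo dimer (k = 0.300 L mol⁻¹ s⁻¹)
    coupling partner + tautomer → target (k = 0.270 L mol⁻¹ s⁻¹)

Alpha's gap over theta, 38 percentage points, shrinks to 0.053 points with the homo dimer step struck out, and to 3.7 points with the back run from tautomer struck out; the two act together. Alpha's own w is 1.12, or 0.575 of Tuesday's. Carry that factor to a neighbour flask, alpha with 0.13 M of partner: y = 66.5%. That flask gives 68.8%.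

(The data are simulated for substances that don't exist; the scatter is artificial.)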